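**Plan**
1. The two ArCH2–C bonds on either side of ring B are cut first (retro-Michael to ortho-quinone methides from Mannich bases). This gives ring A as butyrylfilicinic acid, ring B as commercial phlorbutyrophenone and ring C as the 2-O-methyl ether of 3-methylphlorbutyrophenone.
2. Ring A is then cut at C1–C6 (ring carbonyl to the gem-dimethyl carbon) and at C2–C3 (butanoyl-bearing carbon to the enol carbon). The enabling feature is that ring A is a cyclohexane-1,3,5-trione tautomer: every ring bond joins a carbonyl carbon to an α-carbon, so the ring is a folded 4,4-dimethyl-3,5,7-trioxodecanoate. Quaternary C6 cannot enolize or aromatize, so only Claisen closure ends in a stable vinylogous acid.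
3. Forward, the bis(silyl) dienol ether of methyl isobutyrylacetate captures butyrylketene at its CMe2 terminus (C6–C1). Methoxide then unmasks the tetraketide and closes C2–C3 in the same flask.
4. Ring C is made from 2-methylphloroglucinol (acylation, selective protection, O-methylation), aminomethylated and joined to ring B. The ring B–ring C dimer is aminomethylated and joined to ring A last.
5. The target has no stereocentre, so only site selectivity has to be controlled.

Key step: step 4

Remark: the target is achiral and ring A is drawn as one of several rapidly interconverting enol tautomers; the structure given by the SMILES (ring C with its methyl ether between the butanoyl and C-methyl groups) is taken as the target.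

**Route**

Step 1
Reactants: 1 methyl 4-methyl-3-oxopentanoate
Product: 2 methyl (2Z)-4-methyl-3-(trimethylsilyloxy)pent-2-enoate
Conditions: TMSCl, Et3N, hexane, rt
Reagents that add atoms: chlorotrimethylsilane C[Si](C)(C)Cl
Why: Soft enolization and O-silylation of the chelated β-keto ester enol (silyl enol ether formation) should give the conjugated Z-enol ether, the first stage of a Chan-type diene synthesis.

Step 2
Reactants: 2 methyl (2Z)-4-methyl-3-(trimethylsilyloxy)pent-2-enoate
Product: 3 (1Z)-1-methoxy-4-methyl-1,3-bis(trimethylsilyloxy)penta-1,3-diene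
Conditions: LiN(i-Pr)2, THF, −78 °C; TMSCl, −78 °C → rt; distilled and used at once
Reagents that add atoms: chlorotrimethylsilane C[Si](C)(C)Cl
Why: Kinetic γ-deprotonation of the vinylogous ester at the isopropyl methine and O-silylation of the extended enolate (Chan-type 1,3-bis(silyloxy)diene synthesis) should give the neutral equivalent of the β-keto ester dianion; the ketene acetal geometry is of no consequence.

Step 3
Reactants: 4 2,2,6-trimethyl-4H-1,3-dioxin-4-one
Product: 5 2,2-dimethyl-6-propyl-4H-1,3-dioxin-4-one
Conditions: LiN(i-Pr)2, THF/DMPU, −78 °C; EtI, −78 → −20 °C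
Reagents that add atoms: iodoethane CCI
Why: Vinylogous (γ) alkylation of the lithium dienolate of the dioxinone extends the 6-methyl group to propyl and gives a neutral thermal precursor of butyrylketene.

Step 4
Reactants: 3 (1Z)-1-methoxy-4-methyl-1,3-bis(trimethylsilyloxy)penta-1,3-diene, 5 2,2-dimethyl-6-propyl-4H-1,3-dioxin-4-one
Product: 9 butyrylfilicinic acid (2-butanoyl-3,5-dihydroxy-6,6-dimethylcyclohexa-2,4-dien-1-one), via butyrylketene 6 (not isolated), via silyl ketal cycloadduct 7 (not isolated), via triketo ester 8 (not isolated)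
Conditions: 5 added slowly to 3 (1.5 equiv), toluene, 110 °C, N2 stream; then NaOMe (3 equiv), MeOH, 0 → 40 °C; aq. HCl
Reagents that add atoms: none
Why: Proposed new method: retro-[4+2] of 5 at 110 °C releases butyrylketene 6, whose ketene carbon is captured by the CMe2 terminus of diene 3 in a hetero-[4+2] (or its stepwise Mukaiyama-type equivalent) that makes the C1–C6 bond of ring A and gives silyl ketal 7, a masked 4,4-dimethyl tetraketide; methoxide then removes both silyl groups, the hemiketal opens to the β-diketone enolate of 8, and its central carbon attacks the ester carbonyl (Claisen/Dieckmann) to make the C2–C3 bond with loss of methoxide. The closest known reaction types are the [4+2] capture of dioxinone-derived acylketenes by enol ethers, the γ-acylation of 1,3-bis(silyloxy)dienes and the base-induced Claisen cyclization of 3,5,7-trioxoalkanoates to acylphloroglucinols. Ring A closes in a 6-exo-trig (enolexo) mode, and the dihydropyranone ring of 7 is only transient. No stereocentre is created, since C6 carries two identical methyl groups and the stereocentre of racemic 7 is lost on ring opening. The step needs γ- over α-attack on the diene, which the larger frontier coefficient at the vinylogous terminus should secure, and Claisen closure through carbon over aldol or O-closure, which is secured because quaternary C6 forbids aromatization of any aldol product while the Claisen product is a vinylogous acid whose delocalized anion is the thermodynamic sink.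

Step 5
Reactants: 10 2-methylbenzene-1,3,5-triol (2-methylphloroglucinol)
Product: 11 1-(2,4,6-trihydroxy-3-methylphenyl)butan-1-one
Conditions: PrCOCl, AlCl3, PhNO2/CH2Cl2, 0 °C → rt; aq. HCl
Reagents that add atoms: butanoyl chloride CCCC(=O)Cl
Why: Friedel–Crafts C-acylation of the very electron-rich triol, whose two free ring positions are equivalent, should stop after one acyl group because the ketone deactivates the ring.

Step 6
Reactants: 11 1-(2,4,6-trihydroxy-3-methylphenyl)butan-1-one
Product: 12 1-[2-hydroxy-4,6-bis(methoxymethoxy)-3-methylphenyl]butan-1-one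
Conditions: MOMCl (2.2 equiv), i-Pr2NEt, CH2Cl2, 0 °C
Reagents that add atoms: chloromethyl methyl ether COCCl
Why: Methoxymethyl ether formation (phenol O-alkylation) should take the non-chelated 4-OH and the less hindered 6-OH, while the 2-OH, hydrogen-bonded to the ketone and flanked by the C-methyl group, stays free.

Step 7
Reactants: 12 1-[2-hydroxy-4,6-bis(methoxymethoxy)-3-methylphenyl]butan-1-one
Product: 13 1-[2-methoxy-4,6-bis(methoxymethoxy)-3-methylphenyl]butan-1-one
Conditions: MeI, K2CO3, DMF, 50 °C
Reagents that add atoms: iodomethane CI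
Why: Williamson O-methylation of the one remaining (chelated) phenol fixes the methyl ether between the butanoyl and C-methyl groups.

Step 8
Reactants: 13 1-[2-methoxy-4,6-bis(methoxymethoxy)-3-methylphenyl]butan-1-one
Product: 14 1-(4,6-dihydroxy-2-methoxy-3-methylphenyl)butan-1-one
Conditions: HCl (cat.), MeOH, 50 °C
Reagents that add atoms: none
Why: Acid-catalysed acetal exchange with methanol (MOM cleavage) frees both phenols and leaves the aryl methyl ether and the ketone untouched.

Step 9
Reactants: 14 1-(4,6-dihydroxy-2-methoxy-3-methylphenyl)butan-1-one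
Product: 15 1-[3-[(dimethylamino)methyl]-2,4-dihydroxy-6-methoxy-5-methylphenyl]butan-1-one
Conditions: CH2=NMe2+ I−, Et3N, MeCN, 0 °C → rt
Reagents that add atoms: N,N-dimethylmethyleneiminium iodide (Eschenmoser's salt) C=[N+](C)C.[I-]
Why: Phenolic Mannich reaction with a preformed iminium salt can only occur at the single unsubstituted ring carbon, which lies between the two hydroxyl groups.

Step 10
Reactants: 15 1-[3-[(dimethylamino)methyl]-2,4-dihydroxy-6-methoxy-5-methylphenyl]butan-1-one, 16 1-(2,4,6-trihydroxyphenyl)butan-1-one
Product: 18 1-[3-[(3-butanoyl-2,4,6-trihydroxyphenyl)methyl]-2,4-dihydroxy-6-methoxy-5-methylphenyl]butan-1-one, via ortho-quinone methide 17 (not isolated)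
Conditions: 16 (3 equiv), 1,4-dioxane, 100 °C, N2
Reagents that add atoms: none
Why: Thermal β-elimination of dimethylamine from the phenolic Mannich base should give ortho-quinone methide 17, which the excess phloroglucinol 16 traps by C-alkylation (Michael addition, then rearomatization); the excess of 16 suppresses double alkylation of ring B.

Step 11
Reactants: 18 1-[3-[(3-butanoyl-2,4,6-trihydroxyphenyl)methyl]-2,4-dihydroxy-6-methoxy-5-methylphenyl]butan-1-one
Product: 19 1-[3-[[3-butanoyl-5-[(dimethylamino)methyl]-2,4,6-trihydroxyphenyl]methyl]-2,4-dihydroxy-6-methoxy-5-methylphenyl]butan-1-one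
Conditions: CH2=NMe2+ I−, Et3N, MeCN, 0 °C → rt
Reagents that add atoms: N,N-dimethylmethyleneiminium iodide (Eschenmoser's salt) C=[N+](C)C.[I-]
Why: Phenolic Mannich reaction at the only free ring carbon left in the dimer, the one on ring B.

Step 12
Reactants: 19 1-[3-[[3-butanoyl-5-[(dimethylamino)methyl]-2,4,6-trihydroxyphenyl]methyl]-2,4-dihydroxy-6-methoxy-5-methylphenyl]butan-1-one, 9 butyrylfilicinic acid
Product: 21 2-butanoyl-4-[[3-butanoyl-5-[(3-butanoyl-2,6-dihydroxy-4-methoxy-5-methylphenyl)methyl]-2,4,6-trihydroxyphenyl]methyl]-3,5-dihydroxy-6,6-dimethylcyclohexa-2,4-dien-1-one, via ortho-quinone methide 20 (not isolated)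
Conditions: 9 (1.2 equiv), 1,4-dioxane, 60 °C, N2
Reagents that add atoms: none
Why: The vinylogous acid 9 protonates the benzylic amine, dimethylamine is eliminated to ortho-quinone methide 20, and the enolate of 9 adds through C4 (Michael addition) before ring B rearomatizes; neither partner has another free nucleophilic carbon, so no oligomer can form.

**Compound list**
1 | methyl 4-methyl-3-oxopentanoate | CC(C)C(=O)CC(=O)OC | starting material
2 | methyl (2Z)-4-methyl-3-(trimethylsilyloxy)pent-2-enoate | COC(=O)/C=C(\O[Si](C)(C)C)C(C)C | intermediate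
3 | (1Z)-1-methoxy-4-methyl-1,3-bis(trimethylsilyloxy)penta-1,3-diene | CO/C(O[Si](C)(C)C)=C/C(O[Si](C)(C)C)=C(C)C | intermediate
4 | 2,2,6-trimethyl-4H-1,3-dioxin-4-one | CC1=CC(=O)OC(C)(C)O1 | starting material
5 | 2,2-dimethyl-6-propyl-4H-1,3-dioxin-4-one | CCCC1=CC(=O)OC(C)(C)O1 | intermediate
6 | butyrylketene (3-oxohex-1-en-1-one) | CCCC(=O)C=C=O | intermediate
7 | 2-[(Z)-2-methoxy-2-(trimethylsilyloxy)ethenyl]-3,3-dimethyl-6-propyl-2-(trimethylsilyloxy)-2,3-dihydro-4H-pyran-4-one (racemic) | CCCC1=CC(=O)C(C)(C)C(O[Si](C)(C)C)(/C=C(/OC)O[Si](C)(C)C)O1 | intermediate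
8 | methyl 4,4-dimethyl-3,5,7-trioxodecanoate (present as its sodium enolates) | CCCC(=O)CC(=O)C(C)(C)C(=O)CC(=O)OC | intermediate
9 | butyrylfilicinic acid (2-butanoyl-3,5-dihydroxy-6,6-dimethylcyclohexa-2,4-dien-1-one) | CCCC(=O)C1=C(O)C=C(O)C(C)(C)C1=O | intermediate
10 | 2-methylbenzene-1,3,5-triol | Cc1c(O)cc(O)cc1O | starting material
11 | 1-(2,4,6-trihydroxy-3-methylphenyl)butan-1-one | CCCC(=O)c1c(O)cc(O)c(C)c1O | intermediate
12 | 1-[2-hydroxy-4,6-bis(methoxymethoxy)-3-methylphenyl]butan-1-one | CCCC(=O)c1c(OCOC)cc(OCOC)c(C)c1O | intermediate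
13 | 1-[2-methoxy-4,6-bis(methoxymethoxy)-3-methylphenyl]butan-1-one | CCCC(=O)c1c(OCOC)cc(OCOC)c(C)c1OC | intermediate
14 | 1-(4,6-dihydroxy-2-methoxy-3-methylphenyl)butan-1-one | CCCC(=O)c1c(O)cc(O)c(C)c1OC | intermediate
15 | 1-[3-[(dimethylamino)methyl]-2,4-dihydroxy-6-methoxy-5-methylphenyl]butan-1-one | CCCC(=O)c1c(O)c(CN(C)C)c(O)c(C)c1OC | intermediate
16 | 1-(2,4,6-trihydroxyphenyl)butan-1-one | CCCC(=O)c1c(O)cc(O)cc1O | starting material
17 | 2-butanoyl-5-hydroxy-3-methoxy-4-methyl-6-methylidenecyclohexa-2,4-dien-1-one | C=C1C(=O)C(C(=O)CCC)=C(OC)C(C)=C1O | intermediate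
18 | 1-[3-[(3-butanoyl-2,4,6-trihydroxyphenyl)methyl]-2,4-dihydroxy-6-methoxy-5-methylphenyl]butan-1-one | CCCC(=O)c1c(O)cc(O)c(Cc2c(O)c(C)c(OC)c(C(=O)CCC)c2O)c1O | intermediate
19 | 1-[3-[[3-butanoyl-5-[(dimethylamino)methyl]-2,4,6-trihydroxyphenyl]methyl]-2,4-dihydroxy-6-methoxy-5-methylphenyl]butan-1-one | CCCC(=O)c1c(O)c(CN(C)C)c(O)c(Cc2c(O)c(C)c(OC)c(C(=O)CCC)c2O)c1O | intermediate
20 | 2-butanoyl-4-[(3-butanoyl-2,6-dihydroxy-4-methoxy-5-methylphenyl)methyl]-3,5-dihydroxy-6-methylidenecyclohexa-2,4-dien-1-one | C=C1C(=O)C(C(=O)CCC)=C(O)C(Cc2c(O)c(C)c(OC)c(C(=O)CCC)c2O)=C1O | intermediate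
21 | 2-butanoyl-4-[[3-butanoyl-5-[(3-butanoyl-2,6-dihydroxy-4-methoxy-5-methylphenyl)methyl]-2,4,6-trihydroxyphenyl]methyl]-3,5-dihydroxy-6,6-dimethylcyclohexa-2,4-dien-1-one | CCCC(=O)C1=C(O)C(Cc2c(O)c(Cc3c(O)c(C)c(OC)c(C(=O)CCC)c3O)c(O)c(C(=O)CCC)c2O)=C(O)C(C)(C)C1=O | target

**Step count and risks**
Total step count: 12. Longest linear sequence: 8 steps (steps 5 to 12).

Steps most likely to fail:

1. Step 4 (proposed new method). The ketene may be captured at the α- instead of the γ-carbon of the diene, may dimerize before capture, or the diene may be protodesilylated at 110 °C. After unmasking, retro-Claisen cleavage next to the quaternary carbon or closure through oxygen could compete with the Claisen ring closure. Fallback (known chemistry): the route sets out from 16, which is C-methylated twice at one ring carbon with MeI (2.2 equiv) and NaOMe in MeOH at 0 °C → rt (dearomative gem-dimethylation of an acylphloroglucinol, passing through the mono-C-methyl stage, which is 11). This should give 9 directly, where it rejoins the route, replacing steps 1 to 4. This fallback makes no compound that is not already listed: none F0.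

2. Step 6. The second acetalization may discriminate poorly between the two ketone-flanking phenols, which would place the later methyl ether on the wrong oxygen. Fallback: the route sets out from 11, which is perbenzylated (BnBr, K2CO3, DMF) to 1-[2,4,6-tris(benzyloxy)-3-methylphenyl]butan-1-one F1. Chelation-controlled mono-debenzylation with BCl3 (1 equiv, CH2Cl2, −78 °C) should remove the ortho benzyl ether that is crowded between the ketone and the C-methyl group, giving 1-[4,6-bis(benzyloxy)-2-hydroxy-3-methylphenyl]butan-1-one F2. Methylation (MeI, K2CO3, DMF) gives 1-[4,6-bis(benzyloxy)-2-methoxy-3-methylphenyl]butan-1-one F3, and hydrogenolysis (H2, Pd/C, EtOAc) returns to the route at 14. Site selectivity then rests on selective deprotection and not on selective protection.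

3. Step 12. The methylene bridges may exchange by retro-Michael fragmentation and re-addition, scrambling the three rings; a ring B phenol may cyclodehydrate onto a ring A carbonyl; or elimination of the amine may stall. Fallback with the roles of the partners reversed: the route sets out from 18 (with 9), so step 11 is skipped. Compound 9 is aminomethylated (Eschenmoser's salt, Et3N, MeCN, 0 °C) to 2-butanoyl-4-[(dimethylamino)methyl]-3,5-dihydroxy-6,6-dimethylcyclohexa-2,4-dien-1-one F4. On gentle warming with 18 in 1,4-dioxane, F4 should release 2-butanoyl-3-hydroxy-6,6-dimethyl-4-methylidenecyclohex-2-ene-1,5-dione F5, a strong Michael acceptor that the free carbon of ring B in 18 attacks. The fallback rejoins the route at 21.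

**Further compounds**
F0 | step 4 | none | none
F1 | step 6 | 1-[2,4,6-tris(benzyloxy)-3-methylphenyl]butan-1-one | CCCC(=O)c1c(OCc2ccccc2)cc(OCc2ccccc2)c(C)c1OCc1ccccc1
F2 | step 6 | 1-[4,6-bis(benzyloxy)-2-hydroxy-3-methylphenyl]butan-1-one | CCCC(=O)c1c(OCc2ccccc2)cc(OCc2ccccc2)c(C)c1O
F3 | step 6 | 1-[4,6-bis(benzyloxy)-2-methoxy-3-methylphenyl]butan-1-one | CCCC(=O)c1c(OCc2ccccc2)cc(OCc2ccccc2)c(C)c1OC
F4 | step 12 | 2-butanoyl-4-[(dimethylamino)methyl]-3,5-dihydroxy-6,6-dimethylcyclohexa-2,4-dien-1-one | CCCC(=O)C1=C(O)C(CN(C)C)=C(O)C(C)(C)C1=O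
F5 | step 12 | 2-butanoyl-3-hydroxy-6,6-dimethyl-4-methylidenecyclohex-2-ene-1,5-dione | CCCC(=O)C1=C(O)C(=C)C(=O)C(C)(C)C1=O
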